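**Numbering.** Unprimed locants (O1, C2, C3, C3a, C4–C7, C7a) refer to the dihydrobenzofuran whose benzo ring is ring A; primed locants refer to the dihydrobenzofuran whose benzo ring is ring B. In compound names, ArB = (2R,3R)-3-(3,5-dimethoxyphenyl)-7-methoxy-2-(4-methoxyphenyl)-2,3-dihydro-1-benzofuran-5-yl.

## The problem

Target 40 is made of two 2,3-trans-2,3-diaryl-2,3-dihydrobenzofurans joined by one bond from C3 of the first to C5' of the second. C2 and C2' carry 4-hydroxyphenyl groups, C3' a 3,5-dihydroxyphenyl group, C6 and C7' hydroxyls, and C4 a (Z)-4-hydroxystyryl group. Ring A is a resorcinol (O1 on C7a and OH on C6, meta, with C7–H between) whose two carbon substituents sit on the adjacent carbons C3a and C4. Substitution of a resorcinol does not give this pattern, and the C4 substituent is a hindered Z-olefin next to the C3 branch. The four stereocentres form two remote pairs, (2S,3S) and (2'R,3'R). C2 and C2' are 4-oxybenzylic ether carbons that ionise reversibly in acid and settle trans, so C3 and C3' are the controlling centres. Ring B separates them, so neither can direct the other and each needs reagent control. C3 is benzylic and must never lie α to a carbonyl. The Z-stilbene (isomerisation, capture of a C2 cation), the benzylic C2–O1 and C2'–O1' bonds and the seven phenols will not survive rough treatment, so the olefin is carried as an alkyne and unveiled last. The enabling feature is the ring A pattern itself: heating a 3,4-disubstituted cyclobutenone with an oxyalkyne gives a phenol in which the cyclobutenone C4 and C3 substituents end up on adjacent carbons (C3a, C4), the new OH is ortho to C3a (the future O1) and the alkyne oxygen is meta to it (C6).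

## Retrosynthesis

**40 ⇒ 39.** No skeletal bond is cut; the Z-olefin is traced to diarylalkyne 39. A Z-selective olefination at a C4 aldehyde flanked by the C3 branch would be slow and unselective, and a stilbene would not survive the acid steps before it. The forward reaction must stop at one equivalent of hydrogen on a heptaphenol.

**39 ⇒ 38.** Seven O–alkyl bonds are cut (six methyl, one ethyl). Methyl ethers let every building block be bought and tolerate organolithiums, hydroboration and heat. The price is one Lewis-acid step, placed at the alkyne stage because an alkyne is a far poorer cation trap than the stilbene.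

**38 ⇒ 37.** The C2–O1 bond is cut. C2 is a 4-methoxybenzylic carbon, so its methyl ether ionises in acid and the C7a phenol captures the cation. Closure is reversible and gives the trans ring, so the C2 configuration of 37 is irrelevant and only C3 has to be right. Forming C3–C3a or C2–C3 late would give up this self-correction.

**37 ⇒ 32 + 25.** Ring A is cut at C7a–C7 and C5–C6, to 3-alkynyl-4-alkylcyclobutenone 32 and ethoxyacetylene 25. This is the key step and it writes the whole substitution pattern in one thermal operation. The precursor is much simpler: all six future ring A carbons are present as a four-membered ring plus a two-carbon alkyne. A silyloxyalkyne would allow fluoride unmasking but has to be made. Six methyl ethers must be cleaved anyway, so commercial ethoxyacetylene is used. The forward reaction must be regioselective in the cycloaddition and must leave C3 alone.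

**32 ⇒ 28 + 29.** The bond between the cyclobutenone and the arylethynyl group is cut. Acetylide addition to 3-ethoxycyclobutenone 28 and hydrolysis transposes the carbonyl and places the alkyne on the carbon that becomes C4. A later cross-coupling on ring A would need a halide pattern that is as hard to reach as the target.

**28 ⇒ 24 + 25.** Two ring bonds are cut: (2+2) cycloaddition of the aldoketene from acid 24 with ethoxyacetylene. The acid carries C3 in the β position, so it cannot epimerise.

**24 ⇒ 19 (via 20, 22).** Functional group changes only. The carboxyl carbon is the terminal vinyl carbon of homoallylic alcohol 19. The carbinol is capped as a methyl ether, which cannot lactonise onto the acyl chloride as a γ-silyl ether might, yet still leaves in step 16.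

**19 ⇒ 16 + 17.** The C2–C3 bond is cut: allylboration of 4-methoxybenzaldehyde 17 with E-γ-aryl allylboronate 16 under a chiral phosphoric acid. This sets C3 with no carbonyl ever next to it. A carbene-catalysed homoenolate annulation of an enal with 17 would form the same bond, but its enantiocontrol with simple electron-rich aryl aldehydes is poor and the lactone would need opening and protection. Conjugate addition of a vinyl group followed by ozonolysis would pass through an epimerisable α-aryl aldehyde.

**16 ⇒ 11 + 12.** The C5'–C bond and the C–B bond are cut. Aryl bromide 11 is lithiated and added to acrolein 12, and the acetate 15 is borylated through a π-allyl palladium complex, which gives the E-isomer needed for an anti adduct.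

**11 ⇒ 8 (via 10).** The C3'–C2' bond is cut: an enantioselective intramolecular C–H insertion of a diaryl carbene into the benzylic ether C–H of 8. The reaction gives the cis ring, and acid then epimerises C2' to trans. The method has close precedent for 2,3-diaryl dihydrobenzofurans bearing methoxyaryl groups and an aryl bromide.

**8 ⇒ 1 + 2 + 4.** Hydrazone 8 comes from ketone 7, assembled from salicylaldehyde 1, benzyl chloride 2 and aryl bromide 4 by etherification, Grignard addition and oxidation.

## Roads not taken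

**Alternative 1:** ring A dihydrofuran by Wolff contraction. The cut is C3–C3a. Irradiation of diazoflavanone A1 in methanol shifts the ring A carbon from the carbonyl carbon to C3 and gives, after base equilibration, trans ester A2.
- Merits: ring A comes from a cheap aromatic, C2 is set early, and the C4 chloride is a handle for the alkyne.
- Weak points: A2 carries an ester where the target needs the C3–C5' bond, so ring B must be attached late to a hindered secondary carbon between the C2 aryl and the C4 substituent, or built from the ester. The flavanone C2 can be lost by reversible O1–C2 opening under the basic diazo transfer. An ortho-hindered aryl chloride is a poor coupling partner.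
- Comparison: this road is shorter to the ring A core and needs no thermal cascade. The chosen plan sets against it that the C3–C5' bond exists from bromide 11 onward and ring A is built around it, so the hardest bond is never a late intermolecular coupling.

**Alternative 2:** ring B by dynamic kinetic reduction and fluoride displacement. The cut is O1'–C7a'. Transfer hydrogenation of racemising ketone A3 with RuCl(p-cymene)(TsDPEN), then K2CO3, gives ester A4.
- Merits: both ring B centres come from one catalytic step and the ring is formed trans directly.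
- Weak points: the diarylmethine must racemise faster than reduction in an acidic formate medium. The fluoride is activated only by a para ester and flanked by methoxy, so displacement by a secondary alkoxide needs forcing. The ester handle needs extra steps before the allyl unit can be attached.
- Comparison: for ring B alone this road is better in step count (steps 2–6 here are five operations for the same ring). The chosen plan sets against it precedent on this exact substitution pattern and a bromide that is used directly in step 7. The two are complementary, since A4 could feed the same ring A construction.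

**Alternative 3:** the 3,5-dihydroxyphenyl ring by a polyketide fold. The cut is inside the resorcinol ring on C3'. Mild base folds triketo ester A5 by aldol addition and dehydration to benzoate A6.
- Merits: biomimetic, two phenols arrive free, the bromide is kept.
- Weak points: it spends arene construction on a symmetric ring that is bought as aryl bromide 4. The chain is laborious and can close in the Claisen mode or to a pyranone. C3' sits α to a ketone in A5, so it can epimerise and the furan can open by β-elimination of the phenoxide. The extra ester has to be removed.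
- Comparison: it is milder at the deprotection end, which the chosen plan cannot match. The chosen plan reserves de novo arene synthesis for ring A, where substitution chemistry fails.

Key step: step 15

Assumption: the catalyst antipodes named in steps 5 and 9, Rh2(R-PTAD)4 and (S)-TRIP (Si-face attack on the aldehyde), are taken to give the configurations drawn; if either sense proves opposite, the mirror-image catalyst is used and nothing else changes.

## Route

Step 1
Reactants: 1 5-bromo-2-hydroxy-3-methoxybenzaldehyde; 2 4-methoxybenzyl chloride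
Product: 3 5-bromo-3-methoxy-2-[(4-methoxyphenyl)methoxy]benzaldehyde
Conditions: K2CO3, KI (cat.), DMF, 60 °C
Reagents that add atoms: none
Why: Williamson etherification of the phenol; the benzylic CH2 introduced here becomes C2' and carries the C–H bond used in step 5.

Step 2
Reactants: 3; 4 1-bromo-3,5-dimethoxybenzene
Product: 6 {5-bromo-3-methoxy-2-[(4-methoxyphenyl)methoxy]phenyl}(3,5-dimethoxyphenyl)methanol (racemic), via 3,5-dimethoxyphenylmagnesium bromide 5 (not isolated)
Conditions: Mg, I2 (cat.), THF, reflux; then 3, THF, 0 °C; sat. aq. NH4Cl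
Reagents that add atoms: none
Why: Grignard addition to the aldehyde; the aryl bromide of 3 does not exchange at 0 °C, and the carbinol centre is removed in step 3.

Step 3
Reactants: 6
Product: 7 {5-bromo-3-methoxy-2-[(4-methoxyphenyl)methoxy]phenyl}(3,5-dimethoxyphenyl)methanone
Conditions: MnO2, CH2Cl2, rt
Reagents that add atoms: none
Why: Oxidation of a doubly benzylic alcohol with manganese dioxide; ethers and bromide are inert.

Step 4
Reactants: 7
Product: 8 hydrazone of 7 (E/Z mixture)
Conditions: N2H4·H2O, AcOH (cat.), EtOH, 80 °C, sealed tube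
Reagents that add atoms: hydrazine (as hydrate), NN
Why: Condensation of the hindered diaryl ketone with excess hydrazine; both hydrazone isomers give the same diazo compound.

Step 5
Reactants: 8
Product: 10 (2S,3R)-5-bromo-3-(3,5-dimethoxyphenyl)-7-methoxy-2-(4-methoxyphenyl)-2,3-dihydro-1-benzofuran (cis), via diaryldiazomethane 9 (not isolated)
Conditions: MnO2, CH2Cl2, 0 °C; filter; Rh2(R-PTAD)4 (1 mol %), CH2Cl2, 0 °C
Reagents that add atoms: none
Why: Oxidation gives the donor/donor diazo compound, and the chiral dirhodium carbene inserts into the activated O–CH2Ar C–H bond through a five-membered transition state (intramolecular carbene C–H insertion), closing the ring B furan as the cis isomer. C3' (R) is set by the catalyst; C2' is corrected in step 6.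

Step 6
Reactants: 10
Product: 11 (2R,3R)-5-bromo-3-(3,5-dimethoxyphenyl)-7-methoxy-2-(4-methoxyphenyl)-2,3-dihydro-1-benzofuran (trans; ArB–Br)
Conditions: TFA, CH2Cl2, 0 °C → rt, dilute
Reagents that add atoms: none
Why: Acid reversibly ionises the C2'–O1' bond to the 4-methoxybenzylic cation and reclosure gives the more stable trans ring (acid-mediated epimerisation); C3' is not touched.

Step 7
Reactants: 11; 12 acrolein
Product: 15 1-(ArB)prop-2-en-1-yl acetate (both C1 epimers), via aryllithium 13 (not isolated), via lithium allylic alkoxide 14 (not isolated)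
Conditions: n-BuLi, THF, −78 °C; 12; then Ac2O, −78 → 0 °C
Reagents that add atoms: acetic anhydride, CC(=O)OC(C)=O
Why: Bromine–lithium exchange, 1,2-addition to acrolein and O-acetylation in one flask. The carbinol configuration (and any drift to the linear acetate) is irrelevant because step 8 passes through a π-allyl complex.

Step 8
Reactants: 15
Product: 16 2-[(2E)-3-(ArB)prop-2-en-1-yl]-4,4,5,5-tetramethyl-1,3,2-dioxaborolane
Conditions: B2pin2, Pd2(dba)3 (2.5 mol %), DMSO, 50 °C
Reagents that add atoms: bis(pinacolato)diboron, CC1(C)OB(OC1(C)C)B1OC(C)(C)C(C)(C)O1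
Why: Oxidative addition of the allylic acetate to zerovalent palladium gives a π-allyl complex that is borylated at the unhindered terminus (Miyaura allylic borylation), giving the conjugated E-allylboronate.

Step 9
Reactants: 16; 17 4-methoxybenzaldehyde
Product: 19 (1S,2R)-2-(ArB)-1-(4-methoxyphenyl)but-3-en-1-ol, via pinacol borate 18 (not isolated)
Conditions: (S)-TRIP [(S)-3,3'-bis(2,4,6-triisopropylphenyl)-1,1'-binaphthyl-2,2'-diyl hydrogen phosphate] (5 mol %), 4 Å MS, toluene, −30 → 0 °C; aq. NaHCO3
Reagents that add atoms: none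
Why: Brønsted-acid-catalysed allylboration through a closed chair (Zimmerman–Traxler) transition state; the E-boronate gives the anti adduct and the chiral phosphate selects the Si face of the aldehyde. This fixes the allylic centre (R here, the future 3S) together with the carbinol centre; the remote ring B centres should not interfere.

Step 10
Reactants: 19
Product: 20 1-[(1S,2R)-2-(ArB)-1-methoxybut-3-en-1-yl]-4-methoxybenzene
Conditions: NaH, MeI, THF/DMF, 0 °C → rt
Reagents that add atoms: iodomethane, CI
Why: Williamson methylation; the methyl ether survives the following steps, cannot lactonise onto the acyl chloride of step 13, and is still a leaving group on a 4-methoxybenzylic carbon for step 16.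

Step 11
Reactants: 20
Product: 22 (3R,4S)-3-(ArB)-4-methoxy-4-(4-methoxyphenyl)butan-1-ol, via B-alkyl-9-BBN adduct 21 (not isolated)
Conditions: 9-BBN, THF, 0 °C → rt; then NaOH, H2O2, 0 °C
Reagents that add atoms: hydrogen peroxide, OO
Why: Anti-Markovnikov hydroboration of the terminal vinyl group and oxidation; the allylic centre is not involved.

Step 12
Reactants: 22
Product: 24 (3R,4S)-3-(ArB)-4-methoxy-4-(4-methoxyphenyl)butanoic acid, via aldehyde 23 (not isolated)
Conditions: TEMPO (20 mol %), PhI(OAc)2 (2.2 equiv), MeCN/H2O, rt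
Reagents that add atoms: water, O
Why: Oxoammonium oxidation of the primary alcohol through the aldehyde hydrate to the acid; C3 is β to the carbonyl throughout and cannot epimerise.

Step 13
Reactants: 24; 25 ethoxyacetylene
Product: 28 4-[(1R,2S)-1-(ArB)-2-methoxy-2-(4-methoxyphenyl)ethyl]-3-ethoxycyclobut-2-en-1-one (both C4 epimers), via acid chloride 26 (not isolated), via aldoketene 27 (not isolated)
Conditions: 1-chloro-N,N,2-trimethylprop-1-en-1-amine, CH2Cl2, 0 °C; then added slowly to 25 (3 equiv), Et3N, Et2O, 0 °C → rt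
Reagents that add atoms: none
Why: The chloroenamine forms the acyl chloride without HCl, and triethylamine dehydrohalogenates it to the aldoketene. Ethoxyacetylene captures the ketene in a regioselective (2+2) cycloaddition, its CH carbon bonding to the ketene carbonyl carbon (ketene–alkoxyalkyne cycloaddition). Slow addition keeps the ketene dilute against dimerisation.

Step 14
Reactants: 28; 29 1-ethynyl-4-methoxybenzene
Product: 32 4-[(1R,2S)-1-(ArB)-2-methoxy-2-(4-methoxyphenyl)ethyl]-3-[(4-methoxyphenyl)ethynyl]cyclobut-2-en-1-one (both C4 epimers), via lithium acetylide 30 (not isolated), via lithium cyclobutenolate 31 (not isolated)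
Conditions: 29, n-BuLi, THF, −78 °C; 28, −78 °C; then 1 M HCl, THF, 0 °C
Reagents that add atoms: none
Why: 1,2-Addition of the acetylide to the vinylogous ester carbonyl, then acid hydrolysis of the enol ether with loss of ethanol and carbonyl transposition, the standard route from 3-ethoxycyclobutenones to 3-substituted cyclobutenones. The ring C4–H is not acidic because its enolate would be a cyclobutadiene.

Step 15
Reactants: 32; 25 ethoxyacetylene
Product: 37 2-[(1S,2S)-1-(ArB)-2-methoxy-2-(4-methoxyphenyl)ethyl]-5-ethoxy-3-[(4-methoxyphenyl)ethynyl]phenol, via vinylketene 33 (not isolated), via 4-vinylcyclobutenone 34 (not isolated), via dienylketene 35 (not isolated), via cyclohexadienone 36 (not isolated)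
Conditions: 25 (4 equiv), toluene, 80 °C, sealed tube; excess alkyne removed, then 110 °C if needed
Reagents that add atoms: none
Why: Thermal 4π ring opening of 32 gives vinylketene 33, with the C4 side chain rotating outward. Ethoxyacetylene adds to the ketene in a (2+2) cycloaddition, its nucleophilic CH carbon bonding to the ketene carbonyl carbon (C7a–C7) and its oxygenated carbon to the ketene α-carbon (C6–C5), giving 34. A second 4π opening gives dienylketene 35, which closes ring A by thermal disrotatory 6π electrocyclisation (C7a–C3a), and dienone 36 tautomerises to the phenol. The closest known reaction is the Danheiser benzannulation of cyclobutenones with alkoxy- and silyloxyalkynes; a 3-alkynyl, 4-branched cyclobutenone of this size is an extension in substrate only. No stereocentre is formed, and C3 is attached to a terminus of the triene and is not touched. The step needs regioselectivity, secured by ketene–ynol ether polarity, and chemoselectivity for the electron-rich alkyne over the internal diarylalkyne, secured by the same polarity. The outward rotation puts hydrogen, not the branch, inside at the electrocyclisation terminus and denies the ketene a 1,5-hydrogen shift from C3.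

Step 16
Reactants: 37
Product: 38 (2S,3S)-3-(ArB)-6-ethoxy-2-(4-methoxyphenyl)-4-[(4-methoxyphenyl)ethynyl]-2,3-dihydro-1-benzofuran
Conditions: TFA (5 equiv), CH2Cl2, −20 → 0 °C, dilute
Reagents that add atoms: none
Why: Acid ionises the 4-methoxybenzylic methyl ether (SN1) and the C7a phenol oxygen closes the five-membered ring. Closure is reversible and places the C2 aryl trans to the C3 substituent, so 2S is set by C3. Low temperature and short contact keep the neighbouring alkyne from competing for the cation.

Step 17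
Reactants: 38
Product: 39 (2S,3S)-3-[(2R,3R)-3-(3,5-dihydroxyphenyl)-7-hydroxy-2-(4-hydroxyphenyl)-2,3-dihydro-1-benzofuran-5-yl]-2-(4-hydroxyphenyl)-4-[(4-hydroxyphenyl)ethynyl]-2,3-dihydro-1-benzofuran-6-ol
Conditions: BBr3 (14 equiv), CH2Cl2, −78 °C → rt; then MeOH, H2O, 0 °C
Reagents that add atoms: none
Why: Lewis-acid cleavage of the six aryl methyl ethers and the aryl ethyl ether through aryloxyboron bromides that hydrolyse on work-up. Any transient opening of a C2–O bond recloses to the trans ring, and an alkyne is far less prone to cation capture than the stilbene it stands for.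

Step 18
Reactants: 39
Product: 40 (2S,3S)-3-[(2R,3R)-3-(3,5-dihydroxyphenyl)-7-hydroxy-2-(4-hydroxyphenyl)-2,3-dihydro-1-benzofuran-5-yl]-2-(4-hydroxyphenyl)-4-[(Z)-2-(4-hydroxyphenyl)ethenyl]-2,3-dihydro-1-benzofuran-6-ol (CNP0172909.2)
Conditions: H2 (1 atm), Pd/CaCO3 poisoned with Pb(OAc)2, quinoline, MeOH/EtOAc, rt, dark
Reagents that add atoms: none
Why: Syn delivery of one equivalent of hydrogen on the poisoned palladium surface (Lindlar semihydrogenation) gives the Z-olefin; neutral conditions and exclusion of light protect the product.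

## Compound list

1 | 5-bromo-2-hydroxy-3-methoxybenzaldehyde | COc1cc(Br)cc(C=O)c1O | starting material
2 | 4-methoxybenzyl chloride | COc1ccc(CCl)cc1 | starting material
3 | 5-bromo-3-methoxy-2-[(4-methoxyphenyl)methoxy]benzaldehyde | COc1ccc(COc2c(OC)cc(Br)cc2C=O)cc1 | intermediate
4 | 1-bromo-3,5-dimethoxybenzene | COc1cc(Br)cc(OC)c1 | starting material
5 | 3,5-dimethoxyphenylmagnesium bromide | COc1cc([Mg]Br)cc(OC)c1 | intermediate
6 | {5-bromo-3-methoxy-2-[(4-methoxyphenyl)methoxy]phenyl}(3,5-dimethoxyphenyl)methanol (racemic) | COc1ccc(COc2c(OC)cc(Br)cc2C(O)c2cc(OC)cc(OC)c2)cc1 | intermediate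
7 | {5-bromo-3-methoxy-2-[(4-methoxyphenyl)methoxy]phenyl}(3,5-dimethoxyphenyl)methanone | COc1ccc(COc2c(OC)cc(Br)cc2C(=O)c2cc(OC)cc(OC)c2)cc1 | intermediate
8 | hydrazone of 7 (E/Z mixture) | COc1ccc(COc2c(OC)cc(Br)cc2C(=NN)c2cc(OC)cc(OC)c2)cc1 | intermediate
9 | 5-bromo-1-[diazo(3,5-dimethoxyphenyl)methyl]-3-methoxy-2-[(4-methoxyphenyl)methoxy]benzene | COc1ccc(COc2c(OC)cc(Br)cc2C(=[N+]=[N-])c2cc(OC)cc(OC)c2)cc1 | intermediate
10 | (2S,3R)-5-bromo-3-(3,5-dimethoxyphenyl)-7-methoxy-2-(4-methoxyphenyl)-2,3-dihydro-1-benzofuran (cis) | Brc1cc(OC)c2c(c1)[C@@H](c1cc(OC)cc(OC)c1)[C@@H](c1ccc(OC)cc1)O2 | intermediate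
11 | (2R,3R)-5-bromo-3-(3,5-dimethoxyphenyl)-7-methoxy-2-(4-methoxyphenyl)-2,3-dihydro-1-benzofuran (trans; ArB–Br) | Brc1cc(OC)c2c(c1)[C@@H](c1cc(OC)cc(OC)c1)[C@H](c1ccc(OC)cc1)O2 | intermediate
12 | acrolein | C=CC=O | starting material
13 | ArB–Li (aryllithium) | [Li]c1cc(OC)c2c(c1)[C@@H](c1cc(OC)cc(OC)c1)[C@H](c1ccc(OC)cc1)O2 | intermediate
14 | lithium 1-(ArB)prop-2-en-1-olate (both C1 epimers) | [Li+].[O-]C(C=C)c1cc(OC)c2c(c1)[C@@H](c1cc(OC)cc(OC)c1)[C@H](c1ccc(OC)cc1)O2 | intermediate
15 | 1-(ArB)prop-2-en-1-yl acetate (both C1 epimers) | CC(=O)OC(C=C)c1cc(OC)c2c(c1)[C@@H](c1cc(OC)cc(OC)c1)[C@H](c1ccc(OC)cc1)O2 | intermediate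
16 | 2-[(2E)-3-(ArB)prop-2-en-1-yl]-4,4,5,5-tetramethyl-1,3,2-dioxaborolane | CC1(C)OB(C/C=C/c2cc(OC)c3c(c2)[C@@H](c2cc(OC)cc(OC)c2)[C@H](c2ccc(OC)cc2)O3)OC1(C)C | intermediate
17 | 4-methoxybenzaldehyde | COc1ccc(C=O)cc1 | starting material
18 | 2-{[(1S,2R)-2-(ArB)-1-(4-methoxyphenyl)but-3-en-1-yl]oxy}-4,4,5,5-tetramethyl-1,3,2-dioxaborolane | C=C[C@H](c1cc(OC)c2c(c1)[C@@H](c1cc(OC)cc(OC)c1)[C@H](c1ccc(OC)cc1)O2)[C@@H](c1ccc(OC)cc1)OB1OC(C)(C)C(C)(C)O1 | intermediate
19 | (1S,2R)-2-(ArB)-1-(4-methoxyphenyl)but-3-en-1-ol | C=C[C@H](c1cc(OC)c2c(c1)[C@@H](c1cc(OC)cc(OC)c1)[C@H](c1ccc(OC)cc1)O2)[C@@H](c1ccc(OC)cc1)O | intermediate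
20 | 1-[(1S,2R)-2-(ArB)-1-methoxybut-3-en-1-yl]-4-methoxybenzene | C=C[C@H](c1cc(OC)c2c(c1)[C@@H](c1cc(OC)cc(OC)c1)[C@H](c1ccc(OC)cc1)O2)[C@@H](c1ccc(OC)cc1)OC | intermediate
21 | 9-[(3R,4S)-3-(ArB)-4-methoxy-4-(4-methoxyphenyl)butyl]-9-borabicyclo[3.3.1]nonane | C1CCC2CCCC1B2CC[C@H](c1cc(OC)c2c(c1)[C@@H](c1cc(OC)cc(OC)c1)[C@H](c1ccc(OC)cc1)O2)[C@@H](c1ccc(OC)cc1)OC | intermediate
22 | (3R,4S)-3-(ArB)-4-methoxy-4-(4-methoxyphenyl)butan-1-ol | OCC[C@H](c1cc(OC)c2c(c1)[C@@H](c1cc(OC)cc(OC)c1)[C@H](c1ccc(OC)cc1)O2)[C@@H](c1ccc(OC)cc1)OC | intermediate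
23 | (3R,4S)-3-(ArB)-4-methoxy-4-(4-methoxyphenyl)butanal | O=CC[C@H](c1cc(OC)c2c(c1)[C@@H](c1cc(OC)cc(OC)c1)[C@H](c1ccc(OC)cc1)O2)[C@@H](c1ccc(OC)cc1)OC | intermediate
24 | (3R,4S)-3-(ArB)-4-methoxy-4-(4-methoxyphenyl)butanoic acid | OC(=O)C[C@H](c1cc(OC)c2c(c1)[C@@H](c1cc(OC)cc(OC)c1)[C@H](c1ccc(OC)cc1)O2)[C@@H](c1ccc(OC)cc1)OC | intermediate
25 | ethoxyacetylene | C#COCC | starting material
26 | (3R,4S)-3-(ArB)-4-methoxy-4-(4-methoxyphenyl)butanoyl chloride | ClC(=O)C[C@H](c1cc(OC)c2c(c1)[C@@H](c1cc(OC)cc(OC)c1)[C@H](c1ccc(OC)cc1)O2)[C@@H](c1ccc(OC)cc1)OC | intermediate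
27 | (3R,4S)-3-(ArB)-4-methoxy-4-(4-methoxyphenyl)but-1-en-1-one (aldoketene) | O=C=C[C@H](c1cc(OC)c2c(c1)[C@@H](c1cc(OC)cc(OC)c1)[C@H](c1ccc(OC)cc1)O2)[C@@H](c1ccc(OC)cc1)OC | intermediate
28 | 4-[(1R,2S)-1-(ArB)-2-methoxy-2-(4-methoxyphenyl)ethyl]-3-ethoxycyclobut-2-en-1-one (both C4 epimers) | CCOC1=CC(=O)C1[C@H](c1cc(OC)c2c(c1)[C@@H](c1cc(OC)cc(OC)c1)[C@H](c1ccc(OC)cc1)O2)[C@@H](c1ccc(OC)cc1)OC | intermediate
29 | 1-ethynyl-4-methoxybenzene | COc1ccc(C#C)cc1 | starting material
30 | lithium (4-methoxyphenyl)acetylide | COc1ccc(C#C[Li])cc1 | intermediate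
31 | lithium 4-[(1R,2S)-1-(ArB)-2-methoxy-2-(4-methoxyphenyl)ethyl]-3-ethoxy-1-[(4-methoxyphenyl)ethynyl]cyclobut-2-en-1-olate (ring diastereomers) | [Li+].[O-]C1(C#Cc2ccc(OC)cc2)C=C(OCC)C1[C@H](c1cc(OC)c2c(c1)[C@@H](c1cc(OC)cc(OC)c1)[C@H](c1ccc(OC)cc1)O2)[C@@H](c1ccc(OC)cc1)OC | intermediate
32 | 4-[(1R,2S)-1-(ArB)-2-methoxy-2-(4-methoxyphenyl)ethyl]-3-[(4-methoxyphenyl)ethynyl]cyclobut-2-en-1-one (both C4 epimers) | O=C1C=C(C#Cc2ccc(OC)cc2)C1[C@H](c1cc(OC)c2c(c1)[C@@H](c1cc(OC)cc(OC)c1)[C@H](c1ccc(OC)cc1)O2)[C@@H](c1ccc(OC)cc1)OC | intermediate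
33 | (3Z,5R,6S)-5-(ArB)-6-methoxy-6-(4-methoxyphenyl)-3-[(4-methoxyphenyl)ethynyl]hexa-1,3-dien-1-one (side chain trans to the ketene carbon) | O=C=C/C(C#Cc1ccc(OC)cc1)=C/[C@H](c1cc(OC)c2c(c1)[C@@H](c1cc(OC)cc(OC)c1)[C@H](c1ccc(OC)cc1)O2)[C@@H](c1ccc(OC)cc1)OC | intermediate
34 | 4-{(1Z,3R,4S)-3-(ArB)-4-methoxy-4-(4-methoxyphenyl)-1-[(4-methoxyphenyl)ethynyl]but-1-en-1-yl}-3-ethoxycyclobut-2-en-1-one | CCOC1=CC(=O)C1/C(C#Cc1ccc(OC)cc1)=C/[C@H](c1cc(OC)c2c(c1)[C@@H](c1cc(OC)cc(OC)c1)[C@H](c1ccc(OC)cc1)O2)[C@@H](c1ccc(OC)cc1)OC | intermediate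
35 | (3E,5Z,7R,8S)-7-(ArB)-3-ethoxy-8-methoxy-8-(4-methoxyphenyl)-5-[(4-methoxyphenyl)ethynyl]octa-1,3,5-trien-1-one | O=C=C/C(OCC)=C\C(C#Cc1ccc(OC)cc1)=C\[C@H](c1cc(OC)c2c(c1)[C@@H](c1cc(OC)cc(OC)c1)[C@H](c1ccc(OC)cc1)O2)[C@@H](c1ccc(OC)cc1)OC | intermediate
36 | 6-[(1R,2S)-1-(ArB)-2-methoxy-2-(4-methoxyphenyl)ethyl]-3-ethoxy-5-[(4-methoxyphenyl)ethynyl]cyclohexa-2,4-dien-1-one | O=C1C=C(OCC)C=C(C#Cc2ccc(OC)cc2)C1[C@H](c1cc(OC)c2c(c1)[C@@H](c1cc(OC)cc(OC)c1)[C@H](c1ccc(OC)cc1)O2)[C@@H](c1ccc(OC)cc1)OC | intermediate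
37 | 2-[(1S,2S)-1-(ArB)-2-methoxy-2-(4-methoxyphenyl)ethyl]-5-ethoxy-3-[(4-methoxyphenyl)ethynyl]phenol | COc1ccc(C#Cc2cc(OCC)cc(O)c2[C@H](c2cc(OC)c3c(c2)[C@@H](c2cc(OC)cc(OC)c2)[C@H](c2ccc(OC)cc2)O3)[C@@H](c2ccc(OC)cc2)OC)cc1 | intermediate
38 | (2S,3S)-3-(ArB)-6-ethoxy-2-(4-methoxyphenyl)-4-[(4-methoxyphenyl)ethynyl]-2,3-dihydro-1-benzofuran | COc1ccc(C#Cc2cc(OCC)cc3c2[C@H](c2cc(OC)c4c(c2)[C@@H](c2cc(OC)cc(OC)c2)[C@H](c2ccc(OC)cc2)O4)[C@@H](c2ccc(OC)cc2)O3)cc1 | intermediate
39 | (2S,3S)-3-[(2R,3R)-3-(3,5-dihydroxyphenyl)-7-hydroxy-2-(4-hydroxyphenyl)-2,3-dihydro-1-benzofuran-5-yl]-2-(4-hydroxyphenyl)-4-[(4-hydroxyphenyl)ethynyl]-2,3-dihydro-1-benzofuran-6-ol | Oc1ccc(C#Cc2cc(O)cc3c2[C@H](c2cc(O)c4c(c2)[C@@H](c2cc(O)cc(O)c2)[C@H](c2ccc(O)cc2)O4)[C@@H](c2ccc(O)cc2)O3)cc1 | intermediate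
40 | (2S,3S)-3-[(2R,3R)-3-(3,5-dihydroxyphenyl)-7-hydroxy-2-(4-hydroxyphenyl)-2,3-dihydro-1-benzofuran-5-yl]-2-(4-hydroxyphenyl)-4-[(Z)-2-(4-hydroxyphenyl)ethenyl]-2,3-dihydro-1-benzofuran-6-ol | Oc1ccc(/C=C\c2cc(O)cc3c2[C@H](c2cc(O)c4c(c2)[C@@H](c2cc(O)cc(O)c2)[C@H](c2ccc(O)cc2)O4)[C@@H](c2ccc(O)cc2)O3)cc1 | target

## Step count and risks

Total: 18 steps. Longest linear sequence: 18 steps, from 1 to 40; all other inputs (2, 4, 12, 17, 25, 29) are purchased.

**Step 15 (key step).** Capture of vinylketene 33 by ethoxyacetylene may be slower than its self-condensation. At the temperature needed for the second ring opening, ethoxyacetylene can also lose ethylene by a retro-ene reaction and release ketene, which would acylate the product phenol. Fallback, setting out from 32: the silyl ynol ether (triisopropylsiloxy)ethyne F1, a more nucleophilic ketenophile with no retro-ene pathway (not commercial; prepared by O-silylation of a lithium ynolate), is heated with 32 to give the silyl ether phenol 2-[(1S,2S)-1-(ArB)-2-methoxy-2-(4-methoxyphenyl)ethyl]-3-[(4-methoxyphenyl)ethynyl]-5-[(triisopropylsilyl)oxy]phenol F2. TFA closes ring A to the silyl ether (2S,3S)-3-(ArB)-2-(4-methoxyphenyl)-4-[(4-methoxyphenyl)ethynyl]-6-[(triisopropylsilyl)oxy]-2,3-dihydro-1-benzofuran F3. Bu4NF frees the phenol (2S,3S)-3-(ArB)-2-(4-methoxyphenyl)-4-[(4-methoxyphenyl)ethynyl]-2,3-dihydro-1-benzofuran-6-ol F4. BBr3 then cleaves the six methyl ethers and the route is rejoined at 39.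

**Step 13.** Dimerisation of aldoketene 27, or intramolecular Friedel–Crafts acylation of ring B by 26, may outrun the (2+2) capture because the ketene is hindered by the branched side chain. Fallback, setting out from 24: 26 is dehydrohalogenated with Et3N in the presence of 1,1-diethoxyethene, a more reactive ketenophile. This gives 2-[(1R,2S)-1-(ArB)-2-methoxy-2-(4-methoxyphenyl)ethyl]-3,3-diethoxycyclobutan-1-one F5, which loses ethanol on neutral alumina or gentle warming and rejoins the route at 28.

**Step 9.** The bulky, electron-rich γ-aryl boronate and the electron-rich aldehyde react slowly, so an uncatalysed pathway may erode facial selectivity at C3. Fallback, setting out from 11: Sonogashira coupling with propyne (Pd(PPh3)2Cl2, CuI, Et3N) gives (2R,3R)-3-(3,5-dimethoxyphenyl)-7-methoxy-2-(4-methoxyphenyl)-5-(prop-1-yn-1-yl)-2,3-dihydro-1-benzofuran F6. A transfer-hydrogenative coupling of F6 with 4-methoxybenzyl alcohol (RuH2(CO)(PPh3)3, a chiral ferrocenyl diphosphine of the Josiphos family, Bu4NI, THF, 95 °C) follows. The alkyne isomerises to an allene and serves as an α-aryl allylmetal equivalent, which gives the anti adduct and rejoins the route at 19.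

**Step 17.** Reversible Lewis-acid ionisation of the ring A C2–O1 bond may end in capture of the C2 cation by the neighbouring alkyne (indene formation), and BBr3 may add across the alkyne. Fallback, setting out from 38: dealkylation by SN2 attack of sodium ethanethiolate in DMF at 130–150 °C. It involves no cation and no Lewis acid and returns to the route at 39. The ethyl ether is the slowest to cleave. This detour makes no compound outside the list (entry F0).

## Further compounds

F1 | step 15 | (triisopropylsiloxy)ethyne | C#CO[Si](C(C)C)(C(C)C)C(C)C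
F2 | step 15 | 2-[(1S,2S)-1-(ArB)-2-methoxy-2-(4-methoxyphenyl)ethyl]-3-[(4-methoxyphenyl)ethynyl]-5-[(triisopropylsilyl)oxy]phenol | COc1ccc(C#Cc2cc(O[Si](C(C)C)(C(C)C)C(C)C)cc(O)c2[C@H](c2cc(OC)c3c(c2)[C@@H](c2cc(OC)cc(OC)c2)[C@H](c2ccc(OC)cc2)O3)[C@@H](c2ccc(OC)cc2)OC)cc1
F3 | step 15 | (2S,3S)-3-(ArB)-2-(4-methoxyphenyl)-4-[(4-methoxyphenyl)ethynyl]-6-[(triisopropylsilyl)oxy]-2,3-dihydro-1-benzofuran | COc1ccc(C#Cc2cc(O[Si](C(C)C)(C(C)C)C(C)C)cc3c2[C@H](c2cc(OC)c4c(c2)[C@@H](c2cc(OC)cc(OC)c2)[C@H](c2ccc(OC)cc2)O4)[C@@H](c2ccc(OC)cc2)O3)cc1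
F4 | step 15 | (2S,3S)-3-(ArB)-2-(4-methoxyphenyl)-4-[(4-methoxyphenyl)ethynyl]-2,3-dihydro-1-benzofuran-6-ol | COc1ccc(C#Cc2cc(O)cc3c2[C@H](c2cc(OC)c4c(c2)[C@@H](c2cc(OC)cc(OC)c2)[C@H](c2ccc(OC)cc2)O4)[C@@H](c2ccc(OC)cc2)O3)cc1
F5 | step 13 | 2-[(1R,2S)-1-(ArB)-2-methoxy-2-(4-methoxyphenyl)ethyl]-3,3-diethoxycyclobutan-1-one (both C2 epimers) | CCOC1(OCC)CC(=O)C1[C@H](c1cc(OC)c2c(c1)[C@@H](c1cc(OC)cc(OC)c1)[C@H](c1ccc(OC)cc1)O2)[C@@H](c1ccc(OC)cc1)OC
F6 | step 9 | (2R,3R)-3-(3,5-dimethoxyphenyl)-7-methoxy-2-(4-methoxyphenyl)-5-(prop-1-yn-1-yl)-2,3-dihydro-1-benzofuran | CC#Cc1cc(OC)c2c(c1)[C@@H](c1cc(OC)cc(OC)c1)[C@H](c1ccc(OC)cc1)O2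
F0 | step 17 | none | none
A1 | alternative 1 | 5-chloro-3-diazo-7-methoxy-2-(4-methoxyphenyl)chroman-4-one (C2 as in the target) | COc1cc(Cl)c2C(=O)C(=[N+]=[N-])[C@@H](c3ccc(OC)cc3)Oc2c1
A2 | alternative 1 | methyl trans-4-chloro-6-methoxy-2-(4-methoxyphenyl)-2,3-dihydro-1-benzofuran-3-carboxylate (C2 as in the target) | Clc1cc(OC)cc2c1[C@H](C(=O)OC)[C@@H](c1ccc(OC)cc1)O2
A3 | alternative 2 | methyl 3-[1-(3,5-dimethoxyphenyl)-2-(4-methoxyphenyl)-2-oxoethyl]-4-fluoro-5-methoxybenzoate (racemic) | COC(=O)c1cc(OC)c(F)c(c1)C(c1cc(OC)cc(OC)c1)C(=O)c1ccc(OC)cc1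
A4 | alternative 2 | methyl (2R,3R)-3-(3,5-dimethoxyphenyl)-7-methoxy-2-(4-methoxyphenyl)-2,3-dihydro-1-benzofuran-5-carboxylate | COC(=O)c1cc(OC)c2c(c1)[C@@H](c1cc(OC)cc(OC)c1)[C@H](c1ccc(OC)cc1)O2
A5 | alternative 3 | methyl 7-[trans-5-bromo-7-methoxy-2-(4-methoxyphenyl)-2,3-dihydro-1-benzofuran-3-yl]-3,5,7-trioxoheptanoate (ring B configured as in the target) | Brc1cc(OC)c2c(c1)[C@@H](C(=O)CC(=O)CC(=O)CC(=O)OC)[C@H](c1ccc(OC)cc1)O2
A6 | alternative 3 | methyl 2-[trans-5-bromo-7-methoxy-2-(4-methoxyphenyl)-2,3-dihydro-1-benzofuran-3-yl]-4,6-dihydroxybenzoate (ring B configured as in the target) | Brc1cc(OC)c2c(c1)[C@@H](c1cc(O)cc(O)c1C(=O)OC)[C@H](c1ccc(OC)cc1)O2
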